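**Retrosynthetic overview**

- Feature: ring A carries oxygen on four contiguous carbons, C5, C6, C7 and C8, with C5 and C8 para. These map onto the four carbons of a squarate, and the fusion bond C4a–C8a maps onto the one unsubstituted C=C (C5=C6) of a 2-aryl-3-methoxy-4-pyranone.
- Target ⇒ debenzylation, then 8-O-methylation (the 5-OH is held back by its hydrogen bond to C4=O) ⇒ 2',4'-di-O-benzyl-5,8-dihydroxy-3,6,7-trimethoxyflavone.
- That hydroquinone ⇒ thermal cyclobutenone ring expansion (forms C5–C4a, closes ring A) ⇒ 4-hydroxy-4-(pyranon-6-yl)-2,3-dimethoxycyclobutenone ⇒ C6-magnesiated pyranone + dimethyl squarate.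
- 2-Aryl-3-methoxy-4-pyranone ⇒ Suzuki coupling of 2-bromo-3-methoxy-4-pyranone (from pyromeconic acid) with the 2,4-bis(benzyloxy)phenyl boronate (from 4-bromoresorcinol).
- Ring order: rings B and C are bought and joined first; ring A is formed last, in the key step.

Key step: step 7

Assumption: the target has no stereogenic element, so no enantiocontrol is called for. The two stereocentres that arise on the way (carbinol carbon of 10, ring-fusion carbon of 12) are racemic and are erased within step 7.

Remark on the pyranone: a 3-hydroxy-4-pyranone stands one oxidation level above the enone that an oxidative furfuryl-carbinol ring expansion gives, and the extra halogen oxidant would attack the dibenzyloxyphenyl ring. The hydroxypyranone is therefore taken as the catalogue compound pyromeconic acid and arylated.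

**Route**

Step 1
Reactants: 1 4-bromoresorcinol
Product: 2 2,4-bis(benzyloxy)-1-bromobenzene
Conditions: BnBr (2.2 equiv), K2CO3, DMF, 60 °C
Reagents that add atoms: benzyl bromide, BrCc1ccccc1
Why: Williamson ether synthesis on both phenols gives benzyl ethers that should tolerate the palladium, amide-base and thermal steps and fall to hydrogenolysis at the end.

Step 2
Reactants: 2 2,4-bis(benzyloxy)-1-bromobenzene
Product: 3 2-[2,4-bis(benzyloxy)phenyl]-4,4,5,5-tetramethyl-1,3,2-dioxaborolane
Conditions: B2pin2, Pd(dppf)Cl2 (cat.), KOAc, dioxane, 90 °C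
Reagents that add atoms: bis(pinacolato)diboron, CC1(C)OB(OC1(C)C)B1OC(C)(C)C(C)(C)O1
Why: Miyaura borylation of an aryl bromide, in which acetate is too weak a base to start Suzuki homocoupling of the product.

Step 3
Reactants: 4 pyromeconic acid (3-hydroxy-4H-pyran-4-one)
Product: 5 2-bromo-3-hydroxy-4H-pyran-4-one
Conditions: NBS (1.0 equiv), MeCN, 0 °C to rt
Reagents that add atoms: N-bromosuccinimide, O=C1CCC(=O)N1Br
Why: Electrophilic bromination should go to C2, the β-carbon of the C3 enol and the site at which 3-hydroxy-4-pyranones such as kojic acid take electrophiles.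

Step 4
Reactants: 5 2-bromo-3-hydroxy-4H-pyran-4-one
Product: 6 2-bromo-3-methoxy-4H-pyran-4-one
Conditions: MeI, K2CO3, acetone, 40 °C
Reagents that add atoms: iodomethane, CI
Why: Williamson O-alkylation of the acidic enolic hydroxyl, as in the methylation of maltol and kojic acid.

Step 5
Reactants: 6 2-bromo-3-methoxy-4H-pyran-4-one; 3 2-[2,4-bis(benzyloxy)phenyl]-4,4,5,5-tetramethyl-1,3,2-dioxaborolane
Product: 7 2-[2,4-bis(benzyloxy)phenyl]-3-methoxy-4H-pyran-4-one
Conditions: Pd(OAc)2 (cat.), SPhos, K3PO4, toluene/H2O, 80 °C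
Reagents that add atoms: none
Why: Suzuki–Miyaura coupling, in which the vinylogous acyl bromide C2–Br should add readily to Pd(0) and SPhos copes with the ortho substituents on both partners.

Step 6
Reactants: 7 2-[2,4-bis(benzyloxy)phenyl]-3-methoxy-4H-pyran-4-one; 8 dimethyl squarate
Product: 10 rac-4-{6-[2,4-bis(benzyloxy)phenyl]-5-methoxy-4-oxo-4H-pyran-2-yl}-4-hydroxy-2,3-dimethoxycyclobut-2-en-1-one, via C6-magnesiated pyranone 9 (not isolated)
Conditions: TMPMgCl·LiCl (1.1 equiv), THF, −40 °C; cannulate into 8 (1.2 equiv), THF, −78 °C; sat. aq NH4Cl (no acid)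
Reagents that add atoms: none
Why: Knochel–Hauser magnesiation should remove the C6 proton, the only ring hydrogen next to the ring oxygen and the counterpart of the C2–H of a chromone, and the alkenylmagnesium then adds 1,2 to one of the two equivalent squarate carbonyls, giving a racemic carbinol centre that is erased in step 7.

Step 7
Reactants: 10 rac-4-{6-[2,4-bis(benzyloxy)phenyl]-5-methoxy-4-oxo-4H-pyran-2-yl}-4-hydroxy-2,3-dimethoxycyclobut-2-en-1-one
Product: 13 2-[2,4-bis(benzyloxy)phenyl]-5,8-dihydroxy-3,6,7-trimethoxy-4H-chromen-4-one, via (Z)-dienylketene 11 (not isolated), via 4aH-chromene-4,5-dione tautomer 12 (not isolated)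
Conditions: degassed p-xylene, 130 °C, Ar; concentrate under Ar and use at once
Reagents that add atoms: none
Why: Heat opens the C1–C4 bond of the cyclobutenone by conrotatory 4π electrocyclic ring opening, the donor hydroxyl turning outward, so that (Z)-dienylketene 11 holds the pyranone on the inside, next to the ketene carbon. Thermal disrotatory 6π electrocyclisation then bonds the ketene carbon to pyranone C5 (the ring CH next to C4=O, the future C4a) and so closes the six-membered carbocyclic A ring as dienone 12, whose C4a–H, flanked by two carbonyls, enolises at once to the aromatic hydroquinone 13. The closest known reaction is the Moore rearrangement of squarate-derived 4-alkenyl- and 4-(hetero)aryl-4-hydroxycyclobutenones into hydroquinones; here the pyranone C5=C6 bond plays the alkenyl part, and C5, the β-carbon of the ring enol ether, is the nucleophilic position of a 4-pyranone and is matched to the electrophilic ketene carbon. No stereocentre is set: the carbinol centre of 10 and the ring-fusion centre of 12 both end as sp2 carbons. The step needs torquoselectivity and a single site of closure; the first follows from the outward preference of the hydroxyl, the second from the fact that C6 has only one carbon neighbour in the ring, C5, and the gain of a benzenoid ring drives the sequence. Air is kept out so that the hydroquinone is not oxidised to the 5,8-quinone.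

Step 8
Reactants: 13 2-[2,4-bis(benzyloxy)phenyl]-5,8-dihydroxy-3,6,7-trimethoxy-4H-chromen-4-one
Product: 14 2-[2,4-bis(benzyloxy)phenyl]-5-hydroxy-3,6,7,8-tetramethoxy-4H-chromen-4-one
Conditions: MeI (1.05 equiv), K2CO3 (1.1 equiv), degassed acetone, rt, Ar
Reagents that add atoms: iodomethane, CI
Why: Williamson methylation with one equivalent of electrophile should take the free 8-OH, because the 5-OH sits in a six-membered hydrogen bond to C4=O and is the less nucleophilic phenol, as in the classical partial methylation of 5,8-dihydroxyflavones.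

Step 9
Reactants: 14 2-[2,4-bis(benzyloxy)phenyl]-5-hydroxy-3,6,7,8-tetramethoxy-4H-chromen-4-one
Product: 15 5,2',4'-trihydroxy-3,6,7,8-tetramethoxyflavone (2-(2,4-dihydroxyphenyl)-5-hydroxy-3,6,7,8-tetramethoxy-4H-chromen-4-one)
Conditions: H2 (1 atm), 10% Pd/C, EtOAc/MeOH, rt
Reagents that add atoms: none
Why: Hydrogenolysis should cleave both aryl benzyl ethers while the tetrasubstituted C2=C3 bond of the 3-methoxyflavone and the aryl methyl ethers stay untouched.

**Compound list**

1 | 4-bromoresorcinol | Oc1ccc(Br)c(O)c1 | starting material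
2 | 2,4-bis(benzyloxy)-1-bromobenzene | Brc1ccc(OCc2ccccc2)cc1OCc1ccccc1 | intermediate
3 | 2-[2,4-bis(benzyloxy)phenyl]-4,4,5,5-tetramethyl-1,3,2-dioxaborolane | CC1(C)OB(c2ccc(OCc3ccccc3)cc2OCc2ccccc2)OC1(C)C | intermediate
4 | pyromeconic acid (3-hydroxy-4H-pyran-4-one) | O=c1ccocc1O | starting material
5 | 2-bromo-3-hydroxy-4H-pyran-4-one | O=c1ccoc(Br)c1O | intermediate
6 | 2-bromo-3-methoxy-4H-pyran-4-one | COc1c(Br)occc1=O | intermediate
7 | 2-[2,4-bis(benzyloxy)phenyl]-3-methoxy-4H-pyran-4-one | COc1c(-c2ccc(OCc3ccccc3)cc2OCc2ccccc2)occc1=O | intermediate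
8 | dimethyl squarate (3,4-dimethoxycyclobut-3-ene-1,2-dione) | COC1=C(OC)C(=O)C1=O | starting material
9 | {6-[2,4-bis(benzyloxy)phenyl]-5-methoxy-4-oxo-4H-pyran-2-yl}magnesium chloride (LiCl complex) | COc1c(-c2ccc(OCc3ccccc3)cc2OCc2ccccc2)oc([Mg]Cl)cc1=O | intermediate (not isolated)
10 | rac-4-{6-[2,4-bis(benzyloxy)phenyl]-5-methoxy-4-oxo-4H-pyran-2-yl}-4-hydroxy-2,3-dimethoxycyclobut-2-en-1-one | COC1=C(OC)C(O)(c2cc(=O)c(OC)c(-c3ccc(OCc4ccccc4)cc3OCc3ccccc3)o2)C1=O | intermediate
11 | (3Z)-4-{6-[2,4-bis(benzyloxy)phenyl]-5-methoxy-4-oxo-4H-pyran-2-yl}-4-hydroxy-2,3-dimethoxybuta-1,3-dien-1-one (dienylketene) | O=C=C(OC)/C(OC)=C(/O)c1cc(=O)c(OC)c(-c2ccc(OCc3ccccc3)cc2OCc2ccccc2)o1 | intermediate (not isolated)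
12 | rac-2-[2,4-bis(benzyloxy)phenyl]-8-hydroxy-3,6,7-trimethoxy-4aH-chromene-4,5-dione | COC1=C(OC)C(=O)C2C(=O)C(OC)=C(c3ccc(OCc4ccccc4)cc3OCc3ccccc3)OC2=C1O | intermediate (not isolated)
13 | 2-[2,4-bis(benzyloxy)phenyl]-5,8-dihydroxy-3,6,7-trimethoxy-4H-chromen-4-one | COc1c(OC)c(O)c2c(=O)c(OC)c(-c3ccc(OCc4ccccc4)cc3OCc3ccccc3)oc2c1O | intermediate
14 | 2-[2,4-bis(benzyloxy)phenyl]-5-hydroxy-3,6,7,8-tetramethoxy-4H-chromen-4-one | COc1c(OC)c(O)c2c(=O)c(OC)c(-c3ccc(OCc4ccccc4)cc3OCc3ccccc3)oc2c1OC | intermediate
15 | 5,2',4'-trihydroxy-3,6,7,8-tetramethoxyflavone | COc1c(OC)c(O)c2c(=O)c(OC)c(-c3ccc(O)cc3O)oc2c1OC | target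

**Step count**

Total steps: 9. Longest linear sequence: 7 steps (1 → 2 → 3 → 7 → 10 → 13 → 14 → 15; the branch from 4 is equally long).

**Steps most likely to fail**

1. Step 7 (key step). The 6π closure has to engage a pyranone C=C and may be slower than with a plain alkene or arene. The dienylketene could then be lost to capture of the ketene by its own enol hydroxyl (furanone formation), to reversion or to oligomerisation. The fallback gives up the ring expansion and builds ring C onto a ready-made ring A by classical flavone chemistry. It sets out from 2: bromine–lithium exchange (n-BuLi, THF, −78 °C) and a DMF quench should give 2,4-bis(benzyloxy)benzaldehyde F1. Claisen–Schmidt condensation of F1 with purchased 1-(2-hydroxy-3,4,5,6-tetramethoxyphenyl)ethanone (CC(=O)c1c(O)c(OC)c(OC)c(OC)c1OC; KOH, EtOH) should give (E)-3-[2,4-bis(benzyloxy)phenyl]-1-(2-hydroxy-3,4,5,6-tetramethoxyphenyl)prop-2-en-1-one F2. Oxidative cyclisation (cat. I2, DMSO, 120 °C) should give 2-[2,4-bis(benzyloxy)phenyl]-5,6,7,8-tetramethoxy-4H-chromen-4-one F3. C3 lithiation, borylation and oxidation in one flask (LDA, THF, −78 °C; B(OMe)3; H2O2, AcOH) should give 2-[2,4-bis(benzyloxy)phenyl]-3-hydroxy-5,6,7,8-tetramethoxy-4H-chromen-4-one F4. Methylation (MeI, K2CO3, acetone) should give 2-[2,4-bis(benzyloxy)phenyl]-3,5,6,7,8-pentamethoxy-4H-chromen-4-one F5. BCl3 with pentamethylbenzene as benzyl scavenger (CH2Cl2, −78 to 0 °C) should then cleave the carbonyl-chelated 5-methyl ether together with both benzyl ethers, and the fallback comes back to the route at the target 15.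

2. Step 6. Deprotonation may go to C5, steered by coordination of magnesium to the carbonyl oxygen, and the magnesiated pyranone may add to pyranone that is not yet metalated. The fallback makes the nucleophile by halogen–metal exchange instead of deprotonation and sets out from 7. Zincation with TMPZnCl·LiCl (THF, 25 °C; no magnesium to steer the base, and a zinc species that does not self-add) followed by an iodine quench should give 2-[2,4-bis(benzyloxy)phenyl]-6-iodo-3-methoxy-4H-pyran-4-one F6, whose regiochemistry can be assigned before it is used. Iodine–magnesium exchange (i-PrMgCl·LiCl, THF, −78 °C) should then regenerate 9 cold and free of unmetalated pyranone, and addition to 8 comes back to the route at 10.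

3. Step 8. Alkylation may spill over to the 5-OH, and the hydroquinone anion may be oxidised to the 5,8-quinone by traces of oxygen. The fallback puts the C8 methyl on before ring A exists and sets out from 10. O-Methylation of the tertiary hydroxyl (MeI, Ag2O, MeCN, rt) should give rac-4-{6-[2,4-bis(benzyloxy)phenyl]-5-methoxy-4-oxo-4H-pyran-2-yl}-2,3,4-trimethoxycyclobut-2-en-1-one F7. Thermolysis of F7 under the conditions of step 7 should deliver the C8 methyl ether and the free, chelated 5-OH directly, because the oxygen on the former carbinol carbon becomes O8 and the ketene oxygen becomes O5. This comes back to the route at 14 without passing through 13.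

**Further compounds**

F1 | step 7 | 2,4-bis(benzyloxy)benzaldehyde | O=Cc1ccc(OCc2ccccc2)cc1OCc1ccccc1
F2 | step 7 | (E)-3-[2,4-bis(benzyloxy)phenyl]-1-(2-hydroxy-3,4,5,6-tetramethoxyphenyl)prop-2-en-1-one | COc1c(O)c(C(=O)/C=C/c2ccc(OCc3ccccc3)cc2OCc2ccccc2)c(OC)c(OC)c1OC
F3 | step 7 | 2-[2,4-bis(benzyloxy)phenyl]-5,6,7,8-tetramethoxy-4H-chromen-4-one | COc1c(OC)c(OC)c2c(=O)cc(-c3ccc(OCc4ccccc4)cc3OCc3ccccc3)oc2c1OC
F4 | step 7 | 2-[2,4-bis(benzyloxy)phenyl]-3-hydroxy-5,6,7,8-tetramethoxy-4H-chromen-4-one | COc1c(OC)c(OC)c2c(=O)c(O)c(-c3ccc(OCc4ccccc4)cc3OCc3ccccc3)oc2c1OC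
F5 | step 7 | 2-[2,4-bis(benzyloxy)phenyl]-3,5,6,7,8-pentamethoxy-4H-chromen-4-one | COc1c(OC)c(OC)c2c(=O)c(OC)c(-c3ccc(OCc4ccccc4)cc3OCc3ccccc3)oc2c1OC
F6 | step 6 | 2-[2,4-bis(benzyloxy)phenyl]-6-iodo-3-methoxy-4H-pyran-4-one | COc1c(-c2ccc(OCc3ccccc3)cc2OCc2ccccc2)oc(I)cc1=O
F7 | step 8 | rac-4-{6-[2,4-bis(benzyloxy)phenyl]-5-methoxy-4-oxo-4H-pyran-2-yl}-2,3,4-trimethoxycyclobut-2-en-1-one | COC1=C(OC)C(OC)(c2cc(=O)c(OC)c(-c3ccc(OCc4ccccc4)cc3OCc3ccccc3)o2)C1=O
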